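Ring A is disconnected at C3–C4. C19 sits on the quaternary C4 and lies across ring A from C1, so a C19-to-C1 δ-lactone that carries a (Z)-alkoxyvinyl group (C2=C3) on C1 is an Ireland–Claisen substrate. Its silyl ketene acetal must fold as a boat; one [3,3] shift forms C3–C4, cleaves C1–O, closes ring A, sets C3 and C4 and frees the C19 acid. The precursor 26 is the B/C/D tricycle fused to this lactone, with a tert-butyl ester at C7, a ketal at C12 and a silyl ether at C16. Rings C/D come from an asymmetric Diels–Alder/aldol sequence, ring B from a conjugate addition, alkylation and Michael closure.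

Key step: step 18

Remark: gibberellane numbering is used throughout; α is the face of the C10 methyl and of C19, β the face of 3-OH, H5 and H9.
Remark: C7 is carried as the tert-butyl ester, because a less hindered ester at C7 (6β, cis-1,3 to C1 on ring B) could trap the C1 alkoxide as a bridged lactone and could be enolised in the key step.
Remark: the C1=C2 alkene is reduced with diimide, since catalytic hydrogenation would also cleave the allylic 4-methoxybenzyl ether.
Remark: the antipode of the chromium–salen catalyst in step 2 is the one that gives C8 as drawn; C16 of 7 is carried as one carbinol epimer, and the C4 epimers (from 15 on) and the C10 epimers of 11 converge later, so the SMILES leave these centres open.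

Step 1
Reactants: 1 tert-butyl 4-oxobutanoate
Product: 2 tert-butyl 3-formylbut-3-enoate
Conditions: 37% aq. HCHO, pyrrolidine (10 mol%), EtCO2H (10 mol%), i-PrOH, 45 °C
Reagents that add atoms: formaldehyde C=O
Why: amine-catalysed Mannich condensation and elimination (α-methylenation of an aldehyde) should give the 2-substituted acrolein, with no stereocentre formed.

Step 2
Reactants: 2 tert-butyl 3-formylbut-3-enoate; 3 (E)-3-(tert-butyldimethylsilyloxy)-N,N-dimethylbuta-1,3-dien-1-amine
Product: 4 Diels–Alder adduct, tert-butyl 2-[4-(tert-butyldimethylsilyloxy)-2-(dimethylamino)-1-formylcyclohex-3-en-1-yl]acetate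
Conditions: [Cr(salen*)]SbF6 (5 mol%; salen* = dianion of N,N'-bis(3,5-di-tert-butylsalicylidene)-trans-cyclohexane-1,2-diamine, one antipode), 4 Å sieves, CH2Cl2, −40 °C
Reagents that add atoms: none
Why: enantioselective Diels–Alder reaction of a 1-amino-3-siloxydiene with a 2-substituted acrolein, in which the chiral trivalent chromium Lewis acid shields one face of the bound enal and so sets the quaternary carbon C8.

Step 3
Reactants: 4 Diels–Alder adduct
Product: 5 enol ether, tert-butyl 2-[4-(tert-butyldimethylsilyloxy)-2-(dimethylamino)-1-(2-methoxyethenyl)cyclohex-3-en-1-yl]acetate (E/Z)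
Conditions: Ph3P(CH2OMe)Cl, KN(SiMe3)2, THF, −78 → 0 °C
Reagents that add atoms: (methoxymethyl)triphenylphosphonium chloride COC[P+](c1ccccc1)(c1ccccc1)c1ccccc1.[Cl-]
Why: Wittig methoxymethylenation of the only carbonyl group adds C16 as a masked aldehyde and leaves C8 untouched.

Step 4
Reactants: 5 enol ether
Product: 7 ring C/D hydroxy enone, tert-butyl 2-(6-hydroxy-4-oxobicyclo[3.2.1]oct-2-en-1-yl)acetate (12-oxo, Δ9(11), 16-OH), via keto aldehyde 6 (not isolated)
Conditions: 1 M aq. HCl, THF, 23 °C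
Reagents that add atoms: water O
Why: acid hydrolysis of both enol ethers with β-elimination of Me2NH should unmask the enone and the C16 aldehyde, and the acid-catalysed intramolecular aldol addition of the C13 enol to C16 (5-(enolexo)-exo-trig) closes ring D in the only bridged sense that C8 allows, which sets C13, while dehydration is barred at the bridgehead.

Step 5
Reactants: 7 ring C/D hydroxy enone
Product: 8 16-O-tert-butyldimethylsilyl ether of 7
Conditions: tBuMe2SiOTf, 2,6-lutidine, CH2Cl2, 0 °C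
Reagents that add atoms: tert-butyldimethylsilyl trifluoromethanesulfonate CC(C)(C)[Si](C)(C)OS(=O)(=O)C(F)(F)F
Why: standard O-silylation of a secondary alcohol masks C16 until ring A is complete.

Step 6
Reactants: 9 S-ethyl propanethioate
Product: 10 silyl ketene thioacetal, tert-butyl{[1-(ethylsulfanyl)prop-1-en-1-yl]oxy}dimethylsilane
Conditions: LiN(iPr)2, THF, −78 °C; tBuMe2SiCl, DMPU, −78 → 0 °C
Reagents that add atoms: tert-butyldimethylsilyl chloride CC(C)(C)[Si](C)(C)Cl
Why: enolisation and O-silylation of a thioester give the nucleophile for the conjugate addition; its geometry is of no consequence.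

Step 7
Reactants: 8 silylated ring C/D enone; 10 silyl ketene thioacetal
Product: 11 C9 adduct (9β-H; C9 carries CH(CH3)C(O)SEt = C10, C20, C5; C12 as silyl enol ether; 16-OSi; C8–CH2CO2tBu)
Conditions: tBuMe2SiOTf (10 mol%), CH2Cl2, −78 °C
Reagents that add atoms: none
Why: Mukaiyama–Michael addition with silyl transfer to the non-enolisable enone, in which the nucleophile should add axially to C9 on the face away from the C15–C16 bridge, which sets C9 and leaves C12 masked as its silyl enol ether.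

Step 8
Reactants: 11 C9 adduct
Product: 12 quaternary thioester (C10 carries CH3, CH2OBn = C1 and C(O)SEt = C5)
Conditions: LiN(SiMe3)2 (1.1 equiv), THF, −78 °C; BnOCH2Cl, −78 → −40 °C
Reagents that add atoms: benzyl chloromethyl ether ClCOCc1ccccc1
Why: alkylation of the thioester enolate, formed selectively because the thioester is more acidic than the tert-butyl ester, in which H9 should eclipse the enolate (allylic strain) so that the electrophile enters anti to the quaternary C8, which sets C10.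

Step 9
Reactants: 12 quaternary thioester
Product: 13 C5 aldehyde
Conditions: Et3SiH, Pd/C (10%), acetone, 23 °C
Reagents that add atoms: none
Why: Fukuyama reduction converts the thioester into the aldehyde and should leave the esters, the silyl groups and the benzyl ether intact.

Step 10
Reactants: 13 C5 aldehyde
Product: 14 (E)-enoate (C10–CH=C(CH3)CO2Me; C5=C4, C18, C19)
Conditions: Ph3P=C(CH3)CO2Me, toluene, 100 °C
Reagents that add atoms: methyl 2-(triphenylphosphoranylidene)propanoate COC(=O)C(C)=P(c1ccccc1)(c1ccccc1)c1ccccc1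
Why: Wittig olefination of a non-enolisable aldehyde with a stabilised ylide installs C4, C18 and C19 as the (E)-enoate.

Step 11
Reactants: 14 (E)-enoate
Product: 16 ring B/C/D ketone (12-oxo, 16-OSi, 6β-CO2tBu, 5α-CH(CH3)CO2Me, 5β-H, 10α-CH3, 10β-CH2OBn), via silyl enol ether 15 (not isolated)
Conditions: KOtBu (0.3 equiv), t-BuOH/THF, 0 → 23 °C; then 1 M aq. HCl, THF, 0 °C
Reagents that add atoms: none
Why: intramolecular Michael addition (5-exo-trig) of the C6 ester enolate to C5 closes ring B, where allylic strain about C10–C5 and the bulk of the C1 arm should place the propionate arm α on C5 and equilibration the ester β on C6, and dilute acid then frees the C12 ketone.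

Step 12
Reactants: 16 ring B/C/D ketone
Product: 17 12,12-ethylenedioxy ketal of 16
Conditions: (Me3SiOCH2)2, Me3SiOTf (5 mol%), CH2Cl2, −78 → −20 °C
Reagents that add atoms: 1,2-bis(trimethylsilyloxy)ethane C[Si](C)(C)OCCO[Si](C)(C)C
Why: aprotic ketalisation protects the only ketone, so that C12 needs no redox change and stays masked through the C16 methylenation.

Step 13
Reactants: 17 ketal
Product: 18 C1 alcohol (10β-CH2OH)
Conditions: H2 (1 atm), Pd/C (10%), EtOAc, 23 °C
Reagents that add atoms: none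
Why: hydrogenolysis of the benzyl ether in a substrate without alkenes.

Step 14
Reactants: 18 C1 alcohol
Product: 19 C1 aldehyde (10β-CHO)
Conditions: DMP (1,1,1-triacetoxy-1,2-benziodoxol-3(1H)-one), NaHCO3, CH2Cl2, 23 °C
Reagents that add atoms: none
Why: periodinane oxidation of a neopentyl primary alcohol to a non-enolisable aldehyde.

Step 15
Reactants: 20 4-methoxybenzyl alcohol
Product: 21 4-methoxybenzyl vinyl ether
Conditions: butyl vinyl ether (solvent), Pd(OCOCF3)2 (1 mol%), 4,7-diphenyl-1,10-phenanthroline (1 mol%), Et3N (5 mol%), 75 °C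
Reagents that add atoms: butyl vinyl ether C=COCCCC
Why: palladium-catalysed transfer vinylation of an alcohol.

Step 16
Reactants: 21 4-methoxybenzyl vinyl ether
Product: 23 (Z)-2-bromovinyl 4-methoxybenzyl ether, via dibromide 22 (not isolated)
Conditions: Br2, CH2Cl2, −78 °C; then PhNEt2, toluene, 90 °C
Reagents that add atoms: bromine BrBr
Why: bromine addition to the vinyl ether and amine-induced loss of HBr, a sequence known to favour the (Z)-2-bromovinyl ether.

Step 17
Reactants: 19 C1 aldehyde; 23 (Z)-2-bromovinyl 4-methoxybenzyl ether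
Product: 26 C19-to-C1 δ-lactone with a (Z)-2-(4-methoxybenzyloxy)vinyl group on C1 (C4 epimers), via vinyllithium 24 (not isolated), via lithium alkoxide 25 (not isolated)
Conditions: 23 (1.3 equiv), t-BuLi (2.6 equiv), Et2O, −78 °C; 19, THF, −78 °C; then 0 °C
Reagents that add atoms: none
Why: bromine–lithium exchange with retention, Felkin–Anh addition to the aldehyde (the C5 side is shielded by the 6β ester, so attack past the C10 methyl on the C9 side should set C1 as drawn) and lactonisation of the alkoxide onto the C19 methyl ester, the tert-butyl ester being inert.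

Step 18
Reactants: 26 C19-to-C1 δ-lactone
Product: 29 ring A acid (Δ1, 3β-OPMB, 4β-CH3, 4α-COOH), via silyl ketene acetal 27 (not isolated), via silyl ester 28 (not isolated)
Conditions: LiN(iPr)2 (1.5 equiv), THF, −78 °C; Me3SiCl/Et3N, −78 → 23 °C; toluene, 100 °C; then 5% aq. citric acid
Reagents that add atoms: none
Why: Ireland–Claisen rearrangement of a lactone silyl ketene acetal, a known reaction of alkenyl lactones: LiN(iPr)2 removes H4 of either C4 epimer, Me3SiCl traps the endocyclic ketene acetal 27, and its array C4=C19–O–C1–C2=C3 undergoes a concerted suprafacial [3,3] shift that makes C3–C4, breaks C1–O and moves the alkene to C1=C2. Ring A (C10–C1–C2–C3–C4–C5) closes in the sigmatropic step itself, not by an ionic cyclisation, as O and C19 leave the six-membered ring and C2 and C3 enter it. Because C5–C10 ties C4 to C1, the array can only fold as a boat, with the axial alkenyl arm on C1 lying over the ketene acetal. C4 is controlled by the C1 carbinol: C3 is delivered to the face of C4 on which the alkenyl group stands, so C19 ends α, cis to the C10 methyl, and C18 β. C3 is controlled by the (Z) geometry of the enol ether, which puts the ether oxygen axial and trans to C19 (3β). The step needs deprotonation at C4 and not at C6, which the more acidic lactone and the hindered tert-butyl ester should secure, and it needs the boat, which the lactone ring enforces.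

Step 19
Reactants: 29 ring A acid
Product: 30 1,2-dihydro acid
Conditions: 2-O2NC6H4SO2NHNH2 (10 equiv), Et3N, CH2Cl2, 23 °C
Reagents that add atoms: none
Why: diimide reduction saturates the cis-disubstituted C1=C2 alkene without hydrogenolysis of the allylic 4-methoxybenzyl ether and creates no stereocentre.

Step 20
Reactants: 30 1,2-dihydro acid
Product: 31 16-alcohol
Conditions: Bu4NF, THF, 40 °C
Reagents that add atoms: none
Why: fluoride cleavage of the silyl ether, to which the ketal, both ethers and the tert-butyl ester are inert.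

Step 21
Reactants: 31 16-alcohol
Product: 32 16-ketone
Conditions: DMP, CH2Cl2, 23 °C
Reagents that add atoms: none
Why: periodinane oxidation of the secondary alcohol, with C12 still masked as its ketal.

Step 22
Reactants: 32 16-ketone
Product: 33 16-methylene compound
Conditions: Ph3PCH3Br (5 equiv), KOtBu (5 equiv), THF, 23 → 50 °C
Reagents that add atoms: methyltriphenylphosphonium bromide C[P+](c1ccccc1)(c1ccccc1)c1ccccc1.[Br-]
Why: Wittig methylenation of the only free ketone with excess ylide, which tolerates the C19 carboxylate.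

Step 23
Reactants: 33 16-methylene compound
Product: 34 12-ketone
Conditions: pyridinium p-toluenesulfonate, acetone/H2O, 50 °C
Reagents that add atoms: water O
Why: mild acid hydrolysis of the dioxolane returns the C12 ketone and should spare the exocyclic alkene, the benzylic ether and the tert-butyl ester.

Step 24
Reactants: 34 12-ketone
Product: 35 3β-alcohol (7-tert-butyl ester)
Conditions: DDQ, CH2Cl2/pH 7 buffer, 0 °C
Reagents that add atoms: none
Why: oxidative cleavage of the 4-methoxybenzyl ether under neutral conditions, so that the β-hydroxy acid is never exposed to base.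

Step 25
Reactants: 35 3β-alcohol
Product: 36 CNP0197851.1 (target diacid)
Conditions: Me3SiOTf, 2,6-lutidine, CH2Cl2, 0 °C; then aq. KH2PO4, THF
Reagents that add atoms: none
Why: silyl triflate-mediated cleavage of the tert-butyl ester through its silyl ester, under non-protic conditions chosen to avoid acid-induced isomerisation of the 16-ene.

Compound list
1 | tert-butyl 4-oxobutanoate | O=CCCC(=O)OC(C)(C)C | starting material
2 | tert-butyl 3-formylbut-3-enoate | C=C(C=O)CC(=O)OC(C)(C)C | intermediate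
3 | (E)-3-(tert-butyldimethylsilyloxy)-N,N-dimethylbuta-1,3-dien-1-amine | CN(C)/C=C/C(=C)O[Si](C)(C)C(C)(C)C | starting material
4 | Diels–Alder adduct, tert-butyl 2-[4-(tert-butyldimethylsilyloxy)-2-(dimethylamino)-1-formylcyclohex-3-en-1-yl]acetate (quaternary carbon = C8) | O=C[C@]1(CC(=O)OC(C)(C)C)CCC(O[Si](C)(C)C(C)(C)C)=CC1N(C)C | intermediate
5 | enol ether, 1-(2-methoxyethenyl) analogue of 4 | COC=C[C@]1(CC(=O)OC(C)(C)C)CCC(O[Si](C)(C)C(C)(C)C)=CC1N(C)C | intermediate
6 | keto aldehyde, tert-butyl 2-[4-oxo-1-(2-oxoethyl)cyclohex-2-en-1-yl]acetate | O=CC[C@]1(CC(=O)OC(C)(C)C)CCC(=O)C=C1 | intermediate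
7 | ring C/D hydroxy enone, tert-butyl 2-(6-hydroxy-4-oxobicyclo[3.2.1]oct-2-en-1-yl)acetate | OC1C[C@]2(CC(=O)OC(C)(C)C)C[C@H]1C(=O)C=C2 | intermediate
8 | 16-O-tert-butyldimethylsilyl ether of 7 | CC(C)(C)[Si](C)(C)OC1C[C@]2(CC(=O)OC(C)(C)C)C[C@H]1C(=O)C=C2 | intermediate
9 | S-ethyl propanethioate | CCC(=O)SCC | starting material
10 | tert-butyl{[1-(ethylsulfanyl)prop-1-en-1-yl]oxy}dimethylsilane | CC=C(SCC)O[Si](C)(C)C(C)(C)C | intermediate
11 | C9 adduct (9β-H, C12 silyl enol ether, C10 epimers) | CC(C)(C)[Si](C)(C)OC1C[C@]2(CC(=O)OC(C)(C)C)C[C@H]1C(O[Si](C)(C)C(C)(C)C)=C[C@H]2C(C)C(=O)SCC | intermediate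
12 | quaternary thioester (C10: CH3, CH2OBn, C(O)SEt) | CC(C)(C)[Si](C)(C)OC1C[C@]2(CC(=O)OC(C)(C)C)C[C@H]1C(O[Si](C)(C)C(C)(C)C)=C[C@H]2[C@](C)(COCc3ccccc3)C(=O)SCC | intermediate
13 | C5 aldehyde | CC(C)(C)[Si](C)(C)OC1C[C@]2(CC(=O)OC(C)(C)C)C[C@H]1C(O[Si](C)(C)C(C)(C)C)=C[C@H]2[C@](C)(COCc3ccccc3)C=O | intermediate
14 | (E)-enoate | CC(C)(C)[Si](C)(C)OC1C[C@]2(CC(=O)OC(C)(C)C)C[C@H]1C(O[Si](C)(C)C(C)(C)C)=C[C@H]2[C@](C)(COCc3ccccc3)/C=C(\C)C(=O)OC | intermediate
15 | ring B Michael adduct as C12 silyl enol ether | CC(C)(C)[Si](C)(C)OC1C[C@]23C[C@H]1C(O[Si](C)(C)C(C)(C)C)=C[C@H]2[C@](C)(COCc4ccccc4)[C@@H](C(C)C(=O)OC)[C@@H]3C(=O)OC(C)(C)C | intermediate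
16 | ring B/C/D ketone (12-oxo) | CC(C)(C)[Si](C)(C)OC1C[C@]23C[C@H]1C(=O)C[C@H]2[C@](C)(COCc4ccccc4)[C@@H](C(C)C(=O)OC)[C@@H]3C(=O)OC(C)(C)C | intermediate
17 | 12,12-ethylenedioxy ketal of 16 | CC(C)(C)[Si](C)(C)OC1C[C@]23C[C@H]1C4(OCCO4)C[C@H]2[C@](C)(COCc5ccccc5)[C@@H](C(C)C(=O)OC)[C@@H]3C(=O)OC(C)(C)C | intermediate
18 | C1 alcohol (10β-CH2OH) | CC(C)(C)[Si](C)(C)OC1C[C@]23C[C@H]1C4(OCCO4)C[C@H]2[C@](C)(CO)[C@@H](C(C)C(=O)OC)[C@@H]3C(=O)OC(C)(C)C | intermediate
19 | C1 aldehyde (10β-CHO) | CC(C)(C)[Si](C)(C)OC1C[C@]23C[C@H]1C4(OCCO4)C[C@H]2[C@](C)(C=O)[C@@H](C(C)C(=O)OC)[C@@H]3C(=O)OC(C)(C)C | intermediate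
20 | 4-methoxybenzyl alcohol | COc1ccc(CO)cc1 | starting material
21 | 4-methoxybenzyl vinyl ether | COc1ccc(COC=C)cc1 | intermediate
22 | 1,2-dibromoethyl 4-methoxybenzyl ether | COc1ccc(COC(Br)CBr)cc1 | intermediate
23 | (Z)-2-bromovinyl 4-methoxybenzyl ether | COc1ccc(CO/C=C\Br)cc1 | intermediate
24 | (Z)-2-(4-methoxybenzyloxy)vinyllithium | COc1ccc(CO/C=C\[Li])cc1 | intermediate
25 | C1 carbinol with (Z)-CH=CH–OPMB (lithium alkoxide in the flask) | CC(C)(C)[Si](C)(C)OC1C[C@]23C[C@H]1C4(OCCO4)C[C@H]2[C@](C)([C@@H](O)/C=C\OCc5ccc(OC)cc5)[C@@H](C(C)C(=O)OC)[C@@H]3C(=O)OC(C)(C)C | intermediate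
26 | C19-to-C1 δ-lactone, key precursor (C4 epimers) | CC(C)(C)[Si](C)(C)OC1C[C@]23C[C@H]1C4(OCCO4)C[C@H]2[C@]5(C)[C@H](/C=C\OCc6ccc(OC)cc6)OC(=O)C(C)[C@H]5[C@@H]3C(=O)OC(C)(C)C | intermediate
27 | O-trimethylsilyl ketene acetal of 26 (C4=C19) | CC(C)(C)[Si](C)(C)OC1C[C@]23C[C@H]1C4(OCCO4)C[C@H]2[C@]5(C)[C@H](/C=C\OCc6ccc(OC)cc6)OC(O[Si](C)(C)C)=C(C)[C@H]5[C@@H]3C(=O)OC(C)(C)C | intermediate
28 | trimethylsilyl ester of 29 | CC(C)(C)[Si](C)(C)OC1C[C@]23C[C@H]1C4(OCCO4)C[C@H]2[C@]5(C)C=C[C@H](OCc6ccc(OC)cc6)[C@@](C)(C(=O)O[Si](C)(C)C)[C@H]5[C@@H]3C(=O)OC(C)(C)C | intermediate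
29 | ring A acid (Δ1, 3β-OPMB, 4α-COOH), key product | CC(C)(C)[Si](C)(C)OC1C[C@]23C[C@H]1C4(OCCO4)C[C@H]2[C@]5(C)C=C[C@H](OCc6ccc(OC)cc6)[C@@](C)(C(=O)O)[C@H]5[C@@H]3C(=O)OC(C)(C)C | intermediate
30 | 1,2-dihydro acid | CC(C)(C)[Si](C)(C)OC1C[C@]23C[C@H]1C4(OCCO4)C[C@H]2[C@]5(C)CC[C@H](OCc6ccc(OC)cc6)[C@@](C)(C(=O)O)[C@H]5[C@@H]3C(=O)OC(C)(C)C | intermediate
31 | 16-alcohol | OC1C[C@]23C[C@H]1C4(OCCO4)C[C@H]2[C@]5(C)CC[C@H](OCc6ccc(OC)cc6)[C@@](C)(C(=O)O)[C@H]5[C@@H]3C(=O)OC(C)(C)C | intermediate
32 | 16-ketone | O=C1C[C@]23C[C@H]1C4(OCCO4)C[C@H]2[C@]5(C)CC[C@H](OCc6ccc(OC)cc6)[C@@](C)(C(=O)O)[C@H]5[C@@H]3C(=O)OC(C)(C)C | intermediate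
33 | 16-methylene compound (C12 ketal) | C=C1C[C@]23C[C@H]1C4(OCCO4)C[C@H]2[C@]5(C)CC[C@H](OCc6ccc(OC)cc6)[C@@](C)(C(=O)O)[C@H]5[C@@H]3C(=O)OC(C)(C)C | intermediate
34 | 12-ketone (3β-OPMB, 7-tert-butyl ester) | C=C1C[C@]23C[C@H]1C(=O)C[C@H]2[C@]4(C)CC[C@H](OCc5ccc(OC)cc5)[C@@](C)(C(=O)O)[C@H]4[C@@H]3C(=O)OC(C)(C)C | intermediate
35 | 3β-alcohol, 7-tert-butyl ester | C=C1C[C@]23C[C@H]1C(=O)C[C@H]2[C@]4(C)CC[C@H](O)[C@@](C)(C(=O)O)[C@H]4[C@@H]3C(=O)OC(C)(C)C | intermediate
36 | CNP0197851.1 | C=C1C[C@]23C[C@H]1C(=O)C[C@H]2[C@]1(C)CC[C@H](O)[C@@](C)(C(=O)O)[C@H]1[C@@H]3C(=O)O | target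

Total step count: 25. Longest linear sequence: 22 steps (steps 1–5, 7–14 and 17–25, from 1).

Steps most likely to fail

Step 18. The congested ketene acetal may rearrange slowly, so that deprotonation at C6 or loss of the silyl group back to 26 competes on heating. The fallback keeps the disconnection and uses a neutral Claisen rearrangement; it sets out from 26 and comes back at 29. Reduction of 26 with iBu2AlH (CH2Cl2, −78 °C; the tert-butyl ester is inert) should give the lactol F1. Mesylation and elimination (MsCl, Et3N, then warming) should give the cyclic enol ether F2, a 3,4-dihydro-2H-pyran with C19=C4. Heating this allyl vinyl ether (xylene, 140–180 °C, base-washed glass) should pass through the same boat to the C19 aldehyde F3. Oxidation with NaClO2 (NaH2PO4, 2-methylbut-2-ene) then gives acid 29.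

Step 8. Facial selectivity in the alkylation may be poor or reversed, which would give the C10 epimer. The fallback reverses the order in which the two C10 substituents arrive; it sets out from 8 and comes back at 12. S-ethyl ethanethioate is converted (LiN(iPr)2, tBuMe2SiCl) into the ketene thioacetal F4. Mukaiyama–Michael addition of F4 to 8 (tBuMe2SiOTf cat.) gives the thioacetate adduct F5. LiN(SiMe3)2 and BnOCH2Cl give the benzyloxymethyl thioester F6, whose C10 epimers are of no consequence. LiN(SiMe3)2 and MeI then bring in the methyl group last, so that the same facial preference now leads to 12.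

Step 17. Facial selectivity in the addition to the hindered aldehyde may be poor (C1 epimers), and lactonisation may be incomplete. The fallback sets C1 by reagent control; it sets out from 19 and comes back at 25, which is closed to 26 with catalytic NaH. Alcohol 20 with KH and trichloroethylene gives the (E)-1,2-dichlorovinyl ether F7, and n-BuLi (2 equiv, −78 °C) converts it into the lithium alkoxyacetylide F8. Addition to 19 gives the propargylic alcohols F9 (C1 epimers), and DMP gives the ynone F10. Corey–Bakshi–Shibata reduction (oxazaborolidine antipode chosen for the C1 configuration of 25, catecholborane) gives the carbinol F11. Semihydrogenation over Pd/CaCO3 poisoned with Pb(OAc)2 (quinoline, H2) gives the (Z)-enol ether 25.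

Further compounds
F1 | step 18 | lactol of 26 (C19 hemiacetal) | CC(C)(C)[Si](C)(C)OC1C[C@]23C[C@H]1C4(OCCO4)C[C@H]2[C@]5(C)[C@H](/C=C\OCc6ccc(OC)cc6)OC(O)C(C)[C@H]5[C@@H]3C(=O)OC(C)(C)C
F2 | step 18 | cyclic enol ether (C19=C4 dihydropyran) | CC(C)(C)[Si](C)(C)OC1C[C@]23C[C@H]1C4(OCCO4)C[C@H]2[C@]5(C)[C@H](/C=C\OCc6ccc(OC)cc6)OC=C(C)[C@H]5[C@@H]3C(=O)OC(C)(C)C
F3 | step 18 | C19 aldehyde of ring A (Δ1, 3β-OPMB) | CC(C)(C)[Si](C)(C)OC1C[C@]23C[C@H]1C4(OCCO4)C[C@H]2[C@]5(C)C=C[C@H](OCc6ccc(OC)cc6)[C@@](C)(C=O)[C@H]5[C@@H]3C(=O)OC(C)(C)C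
F4 | step 8 | tert-butyl{[1-(ethylsulfanyl)ethenyl]oxy}dimethylsilane | C=C(SCC)O[Si](C)(C)C(C)(C)C
F5 | step 8 | thioacetate adduct at C9 (C10 = CH2) | CC(C)(C)[Si](C)(C)OC1C[C@]2(CC(=O)OC(C)(C)C)C[C@H]1C(O[Si](C)(C)C(C)(C)C)=C[C@H]2CC(=O)SCC
F6 | step 8 | benzyloxymethyl thioester (C10 epimers) | CC(C)(C)[Si](C)(C)OC1C[C@]2(CC(=O)OC(C)(C)C)C[C@H]1C(O[Si](C)(C)C(C)(C)C)=C[C@H]2C(COCc3ccccc3)C(=O)SCC
F7 | step 17 | (E)-1,2-dichlorovinyl 4-methoxybenzyl ether | COc1ccc(CO/C(Cl)=C\Cl)cc1
F8 | step 17 | lithium (4-methoxybenzyloxy)acetylide | COc1ccc(COC#C[Li])cc1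
F9 | step 17 | propargylic alcohols (C1 epimers) | CC(C)(C)[Si](C)(C)OC1C[C@]23C[C@H]1C4(OCCO4)C[C@H]2[C@](C)(C(O)C#COCc5ccc(OC)cc5)[C@@H](C(C)C(=O)OC)[C@@H]3C(=O)OC(C)(C)C
F10 | step 17 | C1 ynone | CC(C)(C)[Si](C)(C)OC1C[C@]23C[C@H]1C4(OCCO4)C[C@H]2[C@](C)(C(=O)C#COCc5ccc(OC)cc5)[C@@H](C(C)C(=O)OC)[C@@H]3C(=O)OC(C)(C)C
F11 | step 17 | C1 propargylic carbinol, single epimer | CC(C)(C)[Si](C)(C)OC1C[C@]23C[C@H]1C4(OCCO4)C[C@H]2[C@](C)([C@@H](O)C#COCc5ccc(OC)cc5)[C@@H](C(C)C(=O)OC)[C@@H]3C(=O)OC(C)(C)C
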